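**Retrosynthetic overview**
1. The last steps are PMB removal and tigloylation at O8, hydrolysis of a C1 dithiane, and acidic loss of the C3 silyl ether and the C9,C10 acetonide.
2. The strategy rests on the C6–C7 bond. It is the fusion bond shared by the ten-membered carbocycle (C1–C10) and the five-membered lactone (O, C6, C7, C11, C12, with exocyclic C11=C13). It is made from a C6 Z-enal and the C13 bromide of a C7=C11 enoate, and in that one flask the carbocycle closes first and the lactone second.
3. The bromomethyl enoate comes from a C7 aldehyde and methyl acrylate by a Baylis–Hillman reaction and SN2′ bromination. C6 is released and oxidised only afterwards.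
4. A C1–C6 dithiane anion is joined to a C7–C10 aldehyde at C1–C10. Oxidation and chelate-controlled MeMgBr addition then set the C10 methyl carbinol.
5. The C1–C6 piece comes from methyl propiolate (used twice) and propane-1,3-dithiol. The C7–C10 piece comes from D-glucose, whose C4 and C5 become C8 and C9.

Key step: step 24

Remark: germacrane numbering (C1–C15) is used for all intermediates, and the (R,R)-ProPhenol ligand is assumed to give the 3S carbinol, in line with its usual sense of induction for this priority pattern.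

Step 1
Reactants: 1 methyl propiolate; 2 propane-1,3-dithiol
Product: 3 methyl 2-(1,3-dithian-2-yl)acetate
Conditions: NaOMe (0.2 equiv), MeOH–CH2Cl2, −10 °C → rt
Reagents that add atoms: none
Why: Double conjugate (thia-Michael) addition: the first thiolate adds to the ynoate and the second thiol closes the six-membered ring on the β-thioacrylate, which gives C1 as a dithiane next to the C2 methylene and the C3 ester.

Step 2
Reactants: 3 methyl 2-(1,3-dithian-2-yl)acetate
Product: 4 2-(1,3-dithian-2-yl)acetaldehyde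
Conditions: iBu2AlH (1.05 equiv), toluene, −78 °C
Reagents that add atoms: none
Why: Partial reduction of an ester: the aluminium hemiacetal formed by one hydride transfer survives at −78 °C and releases the C3 aldehyde only on work-up, and no base is present that could open the β-thio aldehyde.

Step 3
Reactants: 4 2-(1,3-dithian-2-yl)acetaldehyde; 1 methyl propiolate
Product: 6 methyl (4S)-5-(1,3-dithian-2-yl)-4-hydroxypent-2-ynoate, via alkynylzinc reagent 5 (not isolated)
Conditions: 1 (3 equiv), Me2Zn (3 equiv), (R,R)-ProPhenol (20 mol %), Ph3PO (40 mol %), toluene, 4 °C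
Reagents that add atoms: Me2Zn, C[Zn]C (atoms kept only in 5)
Why: Catalytic asymmetric alkynylation of an aldehyde: the dinuclear zinc–ProPhenol complex holds the aldehyde and the alkynylzinc 5 side by side and sets C3 (S) by reagent control.

Step 4
Reactants: 6 methyl (4S)-5-(1,3-dithian-2-yl)-4-hydroxypent-2-ynoate
Product: 7 methyl (4S)-4-(tert-butyldimethylsilyloxy)-5-(1,3-dithian-2-yl)pent-2-ynoate
Conditions: TBSCl, imidazole, CH2Cl2, 0 °C → rt
Reagents that add atoms: TBSCl, CC(C)(C)[Si](C)(C)Cl
Why: Standard silylation of a secondary alcohol, which blocks lactonisation after the next step and leaves C3 untouched.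

Step 5
Reactants: 7 methyl (4S)-4-(tert-butyldimethylsilyloxy)-5-(1,3-dithian-2-yl)pent-2-ynoate
Product: 9 methyl (2Z,4S)-4-(tert-butyldimethylsilyloxy)-5-(1,3-dithian-2-yl)-3-methylpent-2-enoate, via alkenylcuprate 8 (not isolated)
Conditions: MeLi (2.2 equiv), CuI (1.1 equiv), THF, −78 °C; MeOH quench at −78 °C
Reagents that add atoms: lithium dimethylcuprate (from MeLi and CuI), [Li+].C[Cu-]C
Why: Conjugate syn-carbocupration of the ynoate: methyl and copper add to the same side in 8 and protonation at −78 °C occurs with retention, so that C3 and C6 end up cis (4Z).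

Step 6
Reactants: 9 methyl (2Z,4S)-4-(tert-butyldimethylsilyloxy)-5-(1,3-dithian-2-yl)-3-methylpent-2-enoate
Product: 10 (2Z,4S)-4-(tert-butyldimethylsilyloxy)-5-(1,3-dithian-2-yl)-3-methylpent-2-en-1-ol
Conditions: iBu2AlH (2.3 equiv), CH2Cl2, −78 °C
Reagents that add atoms: none
Why: 1,2-Reduction of the enoate by two hydride transfers, which leaves the Z C4=C5 geometry and the silyl ether untouched.

Step 7
Reactants: 10 (2Z,4S)-4-(tert-butyldimethylsilyloxy)-5-(1,3-dithian-2-yl)-3-methylpent-2-en-1-ol
Product: 11 2-[(2S,3Z)-2,5-bis(tert-butyldimethylsilyloxy)-3-methylpent-3-en-1-yl]-1,3-dithiane (C1–C6 fragment)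
Conditions: TBSCl, imidazole, CH2Cl2, rt
Reagents that add atoms: TBSCl, CC(C)(C)[Si](C)(C)Cl
Why: Standard silylation of the primary allylic alcohol, giving a C6 ether that is stable to alkyllithium and Grignard reagents and can later be cleaved before the secondary C3 ether.

Step 8
Reactants: 12 D-glucose; 13 4-methoxybenzaldehyde dimethyl acetal
Product: 14 4,6-O-[(R)-4-methoxybenzylidene]-D-glucopyranose
Conditions: p-TsOH (cat.), DMF, 55 °C, reduced pressure
Reagents that add atoms: none
Why: Acid-catalysed transacetalisation under thermodynamic control gives the six-membered O4,O6 acetal trans-fused to the pyranose with the aryl group equatorial.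

Step 9
Reactants: 14 4,6-O-[(R)-4-methoxybenzylidene]-D-glucopyranose
Product: 16 2,4-O-[(R)-4-methoxybenzylidene]-D-erythritol, via erythrose acetal 15 (not isolated)
Conditions: NaIO4 (2.2 equiv), NaHCO3, H2O, rt; then NaBH4, 0 °C
Reagents that add atoms: none
Why: Malaprade glycol cleavage excises C1 and C2 of the sugar as formate and leaves C3 as the aldehyde 15, which borohydride reduces in the same flask, so that C4 and C5 of glucose are carried over unchanged as C8 and C9.

Step 10
Reactants: 16 2,4-O-[(R)-4-methoxybenzylidene]-D-erythritol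
Product: 17 1,3-O-(di-tert-butylsilanediyl)-2,4-O-[(R)-4-methoxybenzylidene]-D-erythritol
Conditions: tBu2Si(OTf)2, 2,6-lutidine, CH2Cl2, 0 °C
Reagents that add atoms: tBu2Si(OTf)2, CC(C)(C)[Si](OS(=O)(=O)C(F)(F)F)(OS(=O)(=O)C(F)(F)F)C(C)(C)C
Why: Cyclic silylene protection of a 1,3-diol: O7 and O9 are tied in a six-membered ring trans-fused to the dioxane, a group that cannot migrate to a neighbouring alkoxide and falls to fluoride before any trialkylsilyl ether.

Step 11
Reactants: 17 1,3-O-(di-tert-butylsilanediyl)-2,4-O-[(R)-4-methoxybenzylidene]-D-erythritol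
Product: 18 [(4R,5S)-2,2-di-tert-butyl-5-(4-methoxybenzyloxy)-1,3,2-dioxasilinan-4-yl]methanol
Conditions: iBu2AlH (3 equiv), CH2Cl2, −78 → 0 °C
Reagents that add atoms: none
Why: Reductive opening of the benzylidene-type acetal: aluminium binds the less hindered primary O10, the C–O10 bond breaks and hydride is delivered to the oxocarbenium ion, which leaves the PMB group on the secondary O8.

Step 12
Reactants: 18 [(4R,5S)-2,2-di-tert-butyl-5-(4-methoxybenzyloxy)-1,3,2-dioxasilinan-4-yl]methanol
Product: 19 (4S,5S)-2,2-di-tert-butyl-5-(4-methoxybenzyloxy)-1,3,2-dioxasilinane-4-carbaldehyde (C7–C10 fragment)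
Conditions: (COCl)2, DMSO, CH2Cl2, −78 °C; iPr2NEt, −78 → 0 °C
Reagents that add atoms: none
Why: Swern oxidation of the primary alcohol, run with a hindered amine so that the α-oxygenated C9 centre is not epimerised.

Step 13
Reactants: 11 C1–C6 dithiane; 19 C7–C10 aldehyde
Product: 21 C1–C10 coupled carbinol (both C10 epimers; 3S; O7/O9 silylene; O8 PMB ether), via lithiated dithiane 20 (not isolated)
Conditions: tBuLi (1.05 equiv), THF–HMPA (10:1), −78 °C, 10 min; then 19, −78 °C
Reagents that add atoms: tBuLi, [Li]C(C)(C)C (lithium kept only in 20)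
Why: Corey–Seebach umpolung: the 2-alkyl-1,3-dithiane is deprotonated quickly in the presence of HMPA and the C1 carbanion adds to the C10 aldehyde far faster than it could attack any silyl ether, the C10 configuration being irrelevant because it is erased in the next step.

Step 14
Reactants: 21 C1–C10 coupled carbinol
Product: 22 C10 ketone (2-acyl-1,3-dithiane; 3S,8S,9S)
Conditions: (COCl)2, DMSO, CH2Cl2, −78 °C; iPr2NEt, −78 → 0 °C
Reagents that add atoms: none
Why: Swern oxidation, a method that tolerates thioacetals, turns the hindered C10 carbinol into the 2-acyl-1,3-dithiane.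

Step 15
Reactants: 22 C10 ketone
Product: 23 C7,C9-dihydroxy C10 ketone (3S,8S,9S)
Conditions: HF·pyridine (limited amount), pyridine, THF, −10 °C
Reagents that add atoms: none
Why: Fluoride-mediated desilylation: silicon bearing two oxygen atoms is much more electrophilic than that of the TBS ethers, so a limited amount of buffered HF frees O7 and O9 only.

Step 16
Reactants: 23 C7,C9-dihydroxy C10 ketone
Product: 24 C7 triethylsilyl ether of the C9-hydroxy C10 ketone (3S,8S,9S)
Conditions: TESCl (1.05 equiv), imidazole, CH2Cl2, −40 °C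
Reagents that add atoms: TESCl, CC[Si](Cl)(CC)CC
Why: Selective silylation of the primary C7 hydroxyl at low temperature, the C9 hydroxyl being secondary, hindered and deactivated by the ketone.

Step 17
Reactants: 24 C7 triethylsilyl ether of the C9-hydroxy C10 ketone
Product: 25 C9,C10 diol carrying the C10 methyl group (3S,8S,9S,10S)
Conditions: MeMgBr (4 equiv), Et2O–CH2Cl2, −78 → −30 °C
Reagents that add atoms: MeMgBr, C[Mg]Br
Why: Cram-chelate-controlled Grignard addition: the first equivalent makes the C9 magnesium alkoxide, which chelates the C10 carbonyl (a six-membered chelate through the C8 PMB ether exposes the same face), so methyl attacks anti to C8 and gives 10S, a relation that a dithiane addition to a C10 methyl ketone would reach only against chelation and against enolisation.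

Step 18
Reactants: 25 C9,C10 diol
Product: 26 C9,C10 acetonide (C7 TES ether; C8 PMB ether; C1 dithiane; C3 and C6 TBS ethers; 3S,8S,9S,10S)
Conditions: 2-methoxypropene, PPTS (cat.), CH2Cl2, 0 °C → rt
Reagents that add atoms: 2-methoxypropene, C=C(C)OC
Why: Acid-catalysed ketalisation with an enol ether under anhydrous conditions, which joins O9 and O10 in a dioxolane (C8 and C1 cis on that ring) and cannot engage the silylated O7.

Step 19
Reactants: 26 C9,C10 acetonide
Product: 27 C7 aldehyde (spatial arrangement at C8 unchanged)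
Conditions: (COCl)2 (4 equiv), DMSO, CH2Cl2, −78 → −35 °C; iPr2NEt, −78 → 0 °C
Reagents that add atoms: none
Why: Swern oxidation of a primary triethylsilyl ether: the chlorosulfonium salt attacks the least hindered silyl ether oxygen, chloride takes the silyl group, and the alkoxysulfonium ion collapses to the C7 aldehyde while the TBS ethers stay.

Step 20
Reactants: 27 C7 aldehyde; 28 methyl acrylate
Product: 29 Baylis–Hillman adduct (C7 carbinol epimers; C11=C13 methylene; C12 methyl ester)
Conditions: 28 (excess), quinuclidine (0.5 equiv), MeOH (1 equiv), rt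
Reagents that add atoms: none
Why: Baylis–Hillman reaction: the amine–acrylate zwitterion adds to the activated α-alkoxy aldehyde and forms C7–C11, the C7 carbinol configuration being of no consequence.

Step 21
Reactants: 29 Baylis–Hillman adduct
Product: 31 (Z)-2-(bromomethyl) enoate with C6 TBS ether, via allylic mesylate 30 (not isolated)
Conditions: MsCl, Et3N, CH2Cl2, −40 °C; then LiBr, THF, 0 °C → rt
Reagents that add atoms: LiBr, [Li+].[Br-]; MsCl, CS(=O)(=O)Cl (atoms kept only in 30)
Why: Mesylation followed by SN2′ displacement with bromide, which moves the alkene into conjugation (C7=C11), erases the C7 carbinol centre and gives the thermodynamically preferred isomer with C8 trans to the ester.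

Step 22
Reactants: 31 (Z)-2-(bromomethyl) enoate with C6 TBS ether
Product: 32 C6 allylic alcohol
Conditions: HF·pyridine, THF, 0 °C
Reagents that add atoms: none
Why: Selective desilylation: the primary allylic TBS ether is cleaved well before the hindered secondary C3 ether, and in unbuffered HF·pyridine no free amine is present that could be alkylated by the allylic bromide.

Step 23
Reactants: 32 C6 allylic alcohol
Product: 33 C6 Z-enal with C7=C11 bromomethyl enoate (C1 dithiane; C3 TBS ether; C8 PMB ether; C9,C10 acetonide)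
Conditions: MnO2 (activated, excess), CH2Cl2, rt
Reagents that add atoms: none
Why: Allylic oxidation with MnO2 under neutral heterogeneous conditions, which stops at the enal, keeps the Z geometry and leaves dithiane and bromide alone.

Step 24
Reactants: 33 C6 Z-enal with C7=C11 bromomethyl enoate
Product: 36 ten-membered α-methylene-γ-lactone (3S,6R,7S,8S,9S,10S; 4Z; C8 PMB ether; C1 dithiane; C3 TBS ether; C9,C10 acetonide), via allylchromium species 34 (not isolated), via chromium alkoxide 35 (not isolated)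
Conditions: CrCl2 (10 equiv), DMF–THF, rt, 33 added by syringe pump over 12 h (final 2 mM)
Reagents that add atoms: CrCl2, Cl[Cr]Cl (atoms kept only in 34 and 35)
Why: Two equivalents of divalent chromium reduce the C13–Br bond to the allylchromium 34 (trivalent chromium), which adds through its γ-carbon C7 to the C6 aldehyde in a six-membered Zimmerman–Traxler array (Cr, O, C6, C7, C11, C13), so that C6–C7 forms while the alkene moves to C11=C13; this is the Nozaki–Hiyama allylation in its 2-(alkoxycarbonyl)allyl (Dreiding–Schmidt type) variant, known for α-methylene-γ-butyrolactones and for macrocyclic closures. The ten-membered carbocycle closes by a 10-exo-trig attack on the aldehyde carbon, and the chromium alkoxide 35 then closes the γ-lactone by 5-exo-trig acyl substitution at the C12 ester with loss of methoxide. C6 follows from the chair: allylchromium reagents equilibrate faster than they add, so the bromide geometry should not be transmitted, and the array with both ring branches (C5 on C6, C8 on C7) equatorial gives the anti adduct, that is the 6,7-trans lactone. C7 is controlled by the C8 stereocentre: with H8 eclipsing the allyl unit to minimise A(1,3) strain, the aldehyde reaches C7 anti to the C8–C9 bond, which corresponds to 7S for 8S. The step needs reaction at the aldehyde only, γ- over α-attack, ring closure over oligomerisation, no loss of the C8 oxygen and no Z to E drift of the enal; these are secured by the C1 dithiane (no five-membered closure onto C1), the cyclic transition state, slow addition at high dilution together with the Z C4=C5 alkene and the cis-dioxolane that turn the two chain ends towards each other, the poor leaving ability of the PMB alkoxide, and the neutral aprotic medium.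

Step 25
Reactants: 36 ten-membered α-methylene-γ-lactone
Product: 37 C8 alcohol
Conditions: DDQ (1.3 equiv), CH2Cl2–pH 7 phosphate buffer (10:1), 0 °C
Reagents that add atoms: none
Why: Oxidative cleavage of the PMB ether by hydride abstraction with DDQ, faster at 0 °C in buffered wet CH2Cl2 than attack on the dialkyl dithiane, which is kept at this stage so that the free O8 cannot add to a C1 ketone.

Step 26
Reactants: 37 C8 alcohol; 38 tiglic acid
Product: 40 C8 tiglate, via mixed anhydride 39 (not isolated)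
Conditions: 38, 2,4,6-Cl3C6H2COCl, Et3N, toluene, rt; then 37, DMAP, rt
Reagents that add atoms: 2,4,6-trichlorobenzoyl chloride, O=C(Cl)c1c(Cl)cc(Cl)cc1Cl (atoms kept only in 39)
Why: Yamaguchi esterification: DMAP transfers the tigloyl group of the mixed anhydride 39 to the only free hydroxyl, and the E geometry of the tiglate is the stable one.

Step 27
Reactants: 40 C8 tiglate
Product: 41 C1 ketone
Conditions: MeI (excess), CaCO3, MeCN–H2O (9:1), 40 °C
Reagents that add atoms: water, O
Why: Alkylative hydrolysis of the thioacetal: S-methylation turns sulfur into a leaving group and water captures the thionium ion, non-oxidative conditions that spare the three alkenes.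

Step 28
Reactants: 41 C1 ketone
Product: 42 CNP0106709.2 (3S,6R,7S,8S,9S,10S; 4Z)
Conditions: aq. HF (48 %), MeCN, 0 °C → rt
Reagents that add atoms: none
Why: Acidic global deprotection: aqueous HF cleaves the C3 silyl ether and hydrolyses the strained dioxolane, and no stereocentre is touched.

**Compound list**
1 | methyl propiolate | C#CC(=O)OC | starting material
2 | propane-1,3-dithiol | SCCCS | starting material
3 | methyl 2-(1,3-dithian-2-yl)acetate | COC(=O)CC1SCCCS1 | intermediate
4 | 2-(1,3-dithian-2-yl)acetaldehyde | O=CCC1SCCCS1 | intermediate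
5 | methyl 3-(methylzincio)prop-2-ynoate | C[Zn]C#CC(=O)OC | intermediate
6 | methyl (4S)-5-(1,3-dithian-2-yl)-4-hydroxypent-2-ynoate | COC(=O)C#C[C@@H](O)CC1SCCCS1 | intermediate
7 | methyl (4S)-4-(tert-butyldimethylsilyloxy)-5-(1,3-dithian-2-yl)pent-2-ynoate | COC(=O)C#C[C@@H](O[Si](C)(C)C(C)(C)C)CC1SCCCS1 | intermediate
8 | lithium methyl(alkenyl)cuprate from 7 (Cu on C5, cis to the new C4 methyl) | [Li+].COC(=O)/C([Cu-]C)=C(/C)[C@@H](O[Si](C)(C)C(C)(C)C)CC1SCCCS1 | intermediate
9 | methyl (2Z,4S)-4-(tert-butyldimethylsilyloxy)-5-(1,3-dithian-2-yl)-3-methylpent-2-enoate | COC(=O)/C=C(/C)[C@@H](O[Si](C)(C)C(C)(C)C)CC1SCCCS1 | intermediate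
10 | (2Z,4S)-4-(tert-butyldimethylsilyloxy)-5-(1,3-dithian-2-yl)-3-methylpent-2-en-1-ol | OC/C=C(/C)[C@@H](O[Si](C)(C)C(C)(C)C)CC1SCCCS1 | intermediate
11 | 2-[(2S,3Z)-2,5-bis(tert-butyldimethylsilyloxy)-3-methylpent-3-en-1-yl]-1,3-dithiane | CC(C)(C)[Si](C)(C)OC/C=C(/C)[C@@H](O[Si](C)(C)C(C)(C)C)CC1SCCCS1 | intermediate
12 | D-glucose | OC[C@H]1OC(O)[C@H](O)[C@@H](O)[C@@H]1O | starting material
13 | 4-methoxybenzaldehyde dimethyl acetal | COc1ccc(cc1)C(OC)OC | starting material
14 | 4,6-O-[(R)-4-methoxybenzylidene]-D-glucopyranose | OC1O[C@@H]2CO[C@@H](c3ccc(OC)cc3)O[C@H]2[C@H](O)[C@H]1O | intermediate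
15 | 2,4-O-[(R)-4-methoxybenzylidene]-D-erythrose | O=C[C@@H]1O[C@H](c2ccc(OC)cc2)OC[C@H]1O | intermediate
16 | 2,4-O-[(R)-4-methoxybenzylidene]-D-erythritol | OC[C@@H]1O[C@H](c2ccc(OC)cc2)OC[C@H]1O | intermediate
17 | 1,3-O-(di-tert-butylsilanediyl)-2,4-O-[(R)-4-methoxybenzylidene]-D-erythritol | C1O[Si](C(C)(C)C)(C(C)(C)C)O[C@@H]2CO[C@@H](c3ccc(OC)cc3)O[C@@H]12 | intermediate
18 | [(4R,5S)-2,2-di-tert-butyl-5-(4-methoxybenzyloxy)-1,3,2-dioxasilinan-4-yl]methanol | OC[C@H]1O[Si](C(C)(C)C)(C(C)(C)C)OC[C@@H]1OCc2ccc(OC)cc2 | intermediate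
19 | (4S,5S)-2,2-di-tert-butyl-5-(4-methoxybenzyloxy)-1,3,2-dioxasilinane-4-carbaldehyde | O=C[C@H]1O[Si](C(C)(C)C)(C(C)(C)C)OC[C@@H]1OCc2ccc(OC)cc2 | intermediate
20 | 2-lithio derivative of 11 | CC(C)(C)[Si](C)(C)OC/C=C(/C)[C@@H](O[Si](C)(C)C(C)(C)C)CC1([Li])SCCCS1 | intermediate
21 | C1–C10 coupled carbinol (C10 epimers) | CC(C)(C)[Si](C)(C)OC/C=C(/C)[C@@H](O[Si](C)(C)C(C)(C)C)CC1(SCCCS1)C(O)[C@H]2O[Si](C(C)(C)C)(C(C)(C)C)OC[C@@H]2OCc3ccc(OC)cc3 | intermediate
22 | C10 ketone (2-acyl-1,3-dithiane) | CC(C)(C)[Si](C)(C)OC/C=C(/C)[C@@H](O[Si](C)(C)C(C)(C)C)CC1(SCCCS1)C(=O)[C@H]2O[Si](C(C)(C)C)(C(C)(C)C)OC[C@@H]2OCc3ccc(OC)cc3 | intermediate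
23 | C7,C9-dihydroxy C10 ketone | CC(C)(C)[Si](C)(C)OC/C=C(/C)[C@@H](O[Si](C)(C)C(C)(C)C)CC1(SCCCS1)C(=O)[C@@H](O)[C@@H](OCc2ccc(OC)cc2)CO | intermediate
24 | C7 triethylsilyl ether of the C9-hydroxy C10 ketone | CC(C)(C)[Si](C)(C)OC/C=C(/C)[C@@H](O[Si](C)(C)C(C)(C)C)CC1(SCCCS1)C(=O)[C@@H](O)[C@@H](OCc2ccc(OC)cc2)CO[Si](CC)(CC)CC | intermediate
25 | C9,C10 diol with C10 methyl (3S,8S,9S,10S) | CC(C)(C)[Si](C)(C)OC/C=C(/C)[C@@H](O[Si](C)(C)C(C)(C)C)CC1(SCCCS1)[C@@](C)(O)[C@@H](O)[C@@H](OCc2ccc(OC)cc2)CO[Si](CC)(CC)CC | intermediate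
26 | C9,C10 acetonide, C7 TES ether | CC[Si](CC)(CC)OC[C@H](OCc1ccc(OC)cc1)[C@@H]2OC(C)(C)O[C@]2(C)C3(SCCCS3)C[C@H](O[Si](C)(C)C(C)(C)C)/C(C)=C\CO[Si](C)(C)C(C)(C)C | intermediate
27 | C7 aldehyde | O=C[C@H](OCc1ccc(OC)cc1)[C@@H]2OC(C)(C)O[C@]2(C)C3(SCCCS3)C[C@H](O[Si](C)(C)C(C)(C)C)/C(C)=C\CO[Si](C)(C)C(C)(C)C | intermediate
28 | methyl acrylate | C=CC(=O)OC | starting material
29 | Baylis–Hillman adduct (C7 epimers) | C=C(C(=O)OC)C(O)[C@H](OCc1ccc(OC)cc1)[C@@H]2OC(C)(C)O[C@]2(C)C3(SCCCS3)C[C@H](O[Si](C)(C)C(C)(C)C)/C(C)=C\CO[Si](C)(C)C(C)(C)C | intermediate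
30 | C7 allylic mesylate | C=C(C(=O)OC)C(OS(C)(=O)=O)[C@H](OCc1ccc(OC)cc1)[C@@H]2OC(C)(C)O[C@]2(C)C3(SCCCS3)C[C@H](O[Si](C)(C)C(C)(C)C)/C(C)=C\CO[Si](C)(C)C(C)(C)C | intermediate
31 | (Z)-2-(bromomethyl) enoate, C6 TBS ether | BrC/C(C(=O)OC)=C\[C@H](OCc1ccc(OC)cc1)[C@@H]2OC(C)(C)O[C@]2(C)C3(SCCCS3)C[C@H](O[Si](C)(C)C(C)(C)C)/C(C)=C\CO[Si](C)(C)C(C)(C)C | intermediate
32 | (Z)-2-(bromomethyl) enoate, C6 allylic alcohol | BrC/C(C(=O)OC)=C\[C@H](OCc1ccc(OC)cc1)[C@@H]2OC(C)(C)O[C@]2(C)C3(SCCCS3)C[C@H](O[Si](C)(C)C(C)(C)C)/C(C)=C\CO | intermediate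
33 | C6 Z-enal with C7=C11 bromomethyl enoate (key-step precursor) | BrC/C(C(=O)OC)=C\[C@H](OCc1ccc(OC)cc1)[C@@H]2OC(C)(C)O[C@]2(C)C3(SCCCS3)C[C@H](O[Si](C)(C)C(C)(C)C)/C(C)=C\C=O | intermediate
34 | C13 dichlorochromium allyl species | Cl[Cr](Cl)C/C(C(=O)OC)=C\[C@H](OCc1ccc(OC)cc1)[C@@H]2OC(C)(C)O[C@]2(C)C3(SCCCS3)C[C@H](O[Si](C)(C)C(C)(C)C)/C(C)=C\C=O | intermediate
35 | ten-membered C6 dichlorochromium alkoxide, C12 methyl ester | C=C(C(=O)OC)[C@H]1[C@H](O[Cr](Cl)Cl)/C=C(/C)[C@@H](O[Si](C)(C)C(C)(C)C)CC2(SCCCS2)[C@@]3(C)OC(C)(C)O[C@H]3[C@H]1OCc4ccc(OC)cc4 | intermediate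
36 | ten-membered α-methylene-γ-lactone (key-step product) | C=C1C(=O)O[C@@H]2/C=C(/C)[C@@H](O[Si](C)(C)C(C)(C)C)CC5(SCCCS5)[C@@]3(C)OC(C)(C)O[C@H]3[C@@H](OCc4ccc(OC)cc4)[C@@H]12 | intermediate
37 | C8 alcohol | C=C1C(=O)O[C@@H]2/C=C(/C)[C@@H](O[Si](C)(C)C(C)(C)C)CC5(SCCCS5)[C@@]3(C)OC(C)(C)O[C@H]3[C@@H](O)[C@@H]12 | intermediate
38 | tiglic acid | C/C=C(\C)C(=O)O | starting material
39 | tiglic 2,4,6-trichlorobenzoic anhydride | C/C=C(\C)C(=O)OC(=O)c1c(Cl)cc(Cl)cc1Cl | intermediate
40 | C8 tiglate | C=C1C(=O)O[C@@H]2/C=C(/C)[C@@H](O[Si](C)(C)C(C)(C)C)CC5(SCCCS5)[C@@]3(C)OC(C)(C)O[C@H]3[C@@H](OC(=O)/C(C)=C/C)[C@@H]12 | intermediate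
41 | C1 ketone | C=C1C(=O)O[C@@H]2/C=C(/C)[C@@H](O[Si](C)(C)C(C)(C)C)CC(=O)[C@@]3(C)OC(C)(C)O[C@H]3[C@@H](OC(=O)/C(C)=C/C)[C@@H]12 | intermediate
42 | CNP0106709.2 | C=C1C(=O)O[C@@H]2/C=C(/C)[C@@H](O)CC(=O)[C@@](C)(O)[C@@H](O)[C@@H](OC(=O)/C(C)=C/C)[C@@H]12 | target

**Step count:** 28 steps in total. The longest linear sequence is 23 steps (steps 1–7 and 13–28).

**Steps most likely to fail**

1. Step 24.
   - What may go wrong: the allylchromium may add before it equilibrates and so pass on the geometry of the bromide (C8 cis to C13), which would reverse the relative topicity at C6 and C7. Oligomerisation and β-elimination of the C8 alkoxide can also compete.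
   - Fallback: C6 is set by substitution instead of by the allylation. Setting out from 33, the closure is taken as it comes. The 6-epi lactone F1 is opened with LiOH (THF–H2O, 0 °C) to the 6-epi hydroxy acid F2. F2 is reclosed under Mitsunobu conditions (PPh3, DIAD, toluene, 0 °C), in which the carboxylate displaces the activated allylic C6 oxygen with inversion. The route is rejoined at 36.

2. Step 20.
   - What may go wrong: turnover on the hindered α-alkoxy aldehyde may be slow, which leaves time for amine-induced epimerisation at C8.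
   - Fallback: the catalytic process is replaced by a preformed α-acrylate anion equivalent. Hydroalumination of 1 with iBu2AlH–HMPA (THF, 0 °C) gives [1-(methoxycarbonyl)vinyl]diisobutylaluminium F3, which is added to 27 at −78 → 0 °C. This sets out from 27 and rejoins the route at 29.

3. Step 28.
   - What may go wrong: the acid needed to open the dioxolane next to the C1 ketone may trigger β-elimination of the C3 oxygen or an acyl shift from O8 to O9.
   - Fallback: the order of unmasking is changed. Setting out from 40, aqueous HF in MeCN removes the silyl ether and the acetonide while C1 is still a dithiane, giving the triol dithiane F4. The ketone is then released last under near-neutral alkylative hydrolysis (MeI, CaCO3, MeCN–H2O). The route is rejoined at 42.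

**Further compounds**
F1 | step 24 | 6-epi lactone (6,7-cis; 6S) | C=C1C(=O)O[C@H]2/C=C(/C)[C@@H](O[Si](C)(C)C(C)(C)C)CC5(SCCCS5)[C@@]3(C)OC(C)(C)O[C@H]3[C@@H](OCc4ccc(OC)cc4)[C@@H]12
F2 | step 24 | 6-epi hydroxy acid | C=C(C(=O)O)[C@H]1[C@@H](O)/C=C(/C)[C@@H](O[Si](C)(C)C(C)(C)C)CC2(SCCCS2)[C@@]3(C)OC(C)(C)O[C@H]3[C@H]1OCc4ccc(OC)cc4
F3 | step 20 | [1-(methoxycarbonyl)vinyl]diisobutylaluminium | C=C(C(=O)OC)[Al](CC(C)C)CC(C)C
F4 | step 28 | triol dithiane (C8 tiglate; C3, C9 and C10 hydroxyls free) | C=C1C(=O)O[C@@H]2/C=C(/C)[C@@H](O)CC5(SCCCS5)[C@@](C)(O)[C@@H](O)[C@@H](OC(=O)/C(C)=C/C)[C@@H]12
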